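**Plan**

1. Rings are lettered A–G in the order of the SMILES, atoms numbered in the order written. All hydroxyls are carried as methyl ethers except the C3/C4 catechol of ring D (acetonide); the last cut is global O-demethylation.
2. The central ether O–C1(ring D) is cut first, giving trimer phenol A–B–C (free OH on ring C) and tetramer catechol D–E–F–G. The other five ethers are cut at the aryl carbon that bore bromine: rings B and F from 4-bromo-2,6-dimethoxybenzaldehyde, rings C and E from 6-bromo-2,3,4-trimethoxybenzaldehyde, ring G from 5-bromo-1,2,3-trimethoxybenzene.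
3. Forward: each bromo-aldehyde is attached by copper-catalysed etherification; its CHO sits where the next ether oxygen belongs (para in B/F, ortho in C/E) and is turned into that phenol by Baeyer–Villiger (Dakin-type) oxidation. Chain A→B→C is built in steps 2–5, chain D→E→F→G in steps 6–10.
4. Ring D has no such relay position, but it alone carries a free catechol (C3–OH, C4–OH) next to an aryloxy group (C5–O–ring E). In its o-quinone, C1 is the β-carbon of the enone O=C3–C2=C1, is not enriched by the C5 aryloxy donor, and is flanked by C2–H and C6–H. The ring-C phenol oxygen is therefore added there after anodic oxidation (step 12), with C–H as the only handle and the two ring-D hydroxyls already free.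
5. No stereocentre or stable axis exists, so no stereochemistry has to be set.

Key step: step 12

Remark: the SMILES contains no stereocentre and the diaryl ether axes rotate freely, so "the single enantiomer" is taken to mean the one achiral constitution drawn.

**Route**

Step 1
Reactants: 1 5-bromo-1,2,3-trimethoxybenzene
Product: 2 6-bromo-2,3,4-trimethoxybenzaldehyde
Conditions: Cl2CHOMe, TiCl4, CH2Cl2, −10 to 0 °C; then ice-water
Reagents that add atoms: dichloromethyl methyl ether, COC(Cl)Cl; water, O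
Why: Rieche formylation (electrophilic aromatic substitution) can only occur at the two equivalent free positions of 1, each ortho to one methoxy and para to another, which places CHO next to the C–Br carbon.

Step 2
Reactants: 3 2,4,6-trimethoxyphenol; 4 4-bromo-2,6-dimethoxybenzaldehyde
Product: 5 2,6-dimethoxy-4-(2,4,6-trimethoxyphenoxy)benzaldehyde
Conditions: CuI (10 mol%), picolinic acid (20 mol%), K3PO4, DMSO, 90 °C, Ar
Reagents that add atoms: none
Why: Ullmann-type copper-catalysed diaryl ether synthesis should work because the bromide of 4 has two ortho hydrogens and a para-formyl activator, and the CuI/picolinic acid system is suited to 2,6-disubstituted phenols.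

Step 3
Reactants: 5 2,6-dimethoxy-4-(2,4,6-trimethoxyphenoxy)benzaldehyde
Product: 7 2,6-dimethoxy-4-(2,4,6-trimethoxyphenoxy)phenol, via aryl formate 6 (not isolated)
Conditions: mCPBA, CH2Cl2, 0 °C to rt; then K2CO3 (cat.), MeOH, rt
Reagents that add atoms: meta-chloroperoxybenzoic acid (mCPBA), OOC(=O)c1cccc(Cl)c1
Why: In this Baeyer–Villiger (Dakin-type) oxidation the electron-rich di-ortho-oxygenated aryl group migrates in the Criegee intermediate to give the aryl formate, which methanolysis cleaves to the phenol.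

Step 4
Reactants: 7 2,6-dimethoxy-4-(2,4,6-trimethoxyphenoxy)phenol; 2 6-bromo-2,3,4-trimethoxybenzaldehyde
Product: 8 6-[2,6-dimethoxy-4-(2,4,6-trimethoxyphenoxy)phenoxy]-2,3,4-trimethoxybenzaldehyde
Conditions: CuI (20 mol%), picolinic acid (40 mol%), K3PO4, DMSO, 100 °C, Ar
Reagents that add atoms: none
Why: In this Ullmann-type etherification the ortho-formyl group of 2 assists copper insertion into the C–Br bond, which should offset the steric demand of the 2,6-dimethoxyphenol 7.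

Step 5
Reactants: 8 6-[2,6-dimethoxy-4-(2,4,6-trimethoxyphenoxy)phenoxy]-2,3,4-trimethoxybenzaldehyde
Product: 10 6-[2,6-dimethoxy-4-(2,4,6-trimethoxyphenoxy)phenoxy]-2,3,4-trimethoxyphenol, via aryl formate 9 (not isolated)
Conditions: mCPBA, CH2Cl2, 0 °C to rt; then K2CO3 (cat.), MeOH, rt
Reagents that add atoms: meta-chloroperoxybenzoic acid (mCPBA), OOC(=O)c1cccc(Cl)c1
Why: Baeyer–Villiger (Dakin-type) oxidation with aryl migration converts the CHO flanked by aryloxy and methoxy groups into the ring-C hydroxyl that is the nucleophile of the key step.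

Step 6
Reactants: 11 2,2-dimethyl-1,3-benzodioxol-4-ol; 2 6-bromo-2,3,4-trimethoxybenzaldehyde
Product: 12 6-[(2,2-dimethyl-1,3-benzodioxol-4-yl)oxy]-2,3,4-trimethoxybenzaldehyde
Conditions: CuI (10 mol%), picolinic acid (20 mol%), K3PO4, DMSO, 90 °C, Ar
Reagents that add atoms: none
Why: Ullmann-type etherification of an ortho-formyl-activated bromide with a phenol whose single ortho oxygen is tied back in the dioxole ring should be the least hindered coupling of the route.

Step 7
Reactants: 12 6-[(2,2-dimethyl-1,3-benzodioxol-4-yl)oxy]-2,3,4-trimethoxybenzaldehyde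
Product: 14 6-[(2,2-dimethyl-1,3-benzodioxol-4-yl)oxy]-2,3,4-trimethoxyphenol, via aryl formate 13 (not isolated)
Conditions: mCPBA, CH2Cl2, 0 °C to rt; then K2CO3 (cat.), MeOH, rt
Reagents that add atoms: meta-chloroperoxybenzoic acid (mCPBA), OOC(=O)c1cccc(Cl)c1
Why: Baeyer–Villiger (Dakin-type) oxidation proceeds by aryl migration as before, and the catechol acetonide is stable to the peracid, to 3-chlorobenzoic acid and to carbonate in methanol.

Step 8
Reactants: 14 6-[(2,2-dimethyl-1,3-benzodioxol-4-yl)oxy]-2,3,4-trimethoxyphenol; 4 4-bromo-2,6-dimethoxybenzaldehyde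
Product: 15 4-{6-[(2,2-dimethyl-1,3-benzodioxol-4-yl)oxy]-2,3,4-trimethoxyphenoxy}-2,6-dimethoxybenzaldehyde
Conditions: CuI (10 mol%), picolinic acid (20 mol%), K3PO4, DMSO, 90 °C, Ar
Reagents that add atoms: none
Why: Ullmann-type etherification as in step 2, joining a di-ortho-substituted phenol to the unhindered para-formyl-activated bromide.

Step 9
Reactants: 15 4-{6-[(2,2-dimethyl-1,3-benzodioxol-4-yl)oxy]-2,3,4-trimethoxyphenoxy}-2,6-dimethoxybenzaldehyde
Product: 17 4-{6-[(2,2-dimethyl-1,3-benzodioxol-4-yl)oxy]-2,3,4-trimethoxyphenoxy}-2,6-dimethoxyphenol, via aryl formate 16 (not isolated)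
Conditions: mCPBA, CH2Cl2, 0 °C to rt; then K2CO3 (cat.), MeOH, rt
Reagents that add atoms: meta-chloroperoxybenzoic acid (mCPBA), OOC(=O)c1cccc(Cl)c1
Why: Baeyer–Villiger (Dakin-type) oxidation of the 2,6-dimethoxybenzaldehyde unit gives the ring-F hydroxyl flanked by two methoxy groups.

Step 10
Reactants: 17 4-{6-[(2,2-dimethyl-1,3-benzodioxol-4-yl)oxy]-2,3,4-trimethoxyphenoxy}-2,6-dimethoxyphenol; 1 5-bromo-1,2,3-trimethoxybenzene
Product: 18 4-{2-[3,5-dimethoxy-4-(3,4,5-trimethoxyphenoxy)phenoxy]-3,4,5-trimethoxyphenoxy}-2,2-dimethyl-1,3-benzodioxole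
Conditions: CuI (20 mol%), picolinic acid (40 mol%), K3PO4, DMSO, 110 °C, Ar
Reagents that add atoms: none
Why: Ullmann diaryl ether synthesis between a 2,6-dimethoxyphenol and a 3,4,5-trimethoxyphenyl bromide with two ortho hydrogens is the classical coupling for permethylated phlorotannins, here run with a ligand suited to hindered phenols.

Step 11
Reactants: 18 4-{2-[3,5-dimethoxy-4-(3,4,5-trimethoxyphenoxy)phenoxy]-3,4,5-trimethoxyphenoxy}-2,2-dimethyl-1,3-benzodioxole
Product: 19 3-{2-[3,5-dimethoxy-4-(3,4,5-trimethoxyphenoxy)phenoxy]-3,4,5-trimethoxyphenoxy}benzene-1,2-diol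
Conditions: TFA/H2O 9:1, 40 °C, Ar
Reagents that add atoms: none
Why: Acid-catalysed ketal hydrolysis releases the ring-D catechol, while aryl methyl ethers and diaryl ethers are inert to aqueous TFA.

Step 12
Reactants: 19 3-{2-[3,5-dimethoxy-4-(3,4,5-trimethoxyphenoxy)phenoxy]-3,4,5-trimethoxyphenoxy}benzene-1,2-diol; 10 6-[2,6-dimethoxy-4-(2,4,6-trimethoxyphenoxy)phenoxy]-2,3,4-trimethoxyphenol
Product: 22 hexadeca-O-methyl heptamer catechol, via tetramer o-quinone 20 (not isolated), via heptamer o-quinone 21 (not isolated)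
Conditions: 10 (1.5 equiv), RVC anode/Pt cathode, divided cell, anode held at the foot of the first wave of 19 (about +0.3 V vs Ag/AgCl), n-Bu4NOAc/AcOH, MeCN–CH2Cl2 3:1, 0 °C, 19 added over 6 h, about 4 F/mol; then aq. Na2S2O4
Reagents that add atoms: none
Why: Proposed new method: the anode takes two electrons and two protons from ring D of 19 to give o-quinone 20 (EC mechanism) at a potential where the monophenol 10 and the methoxyarene rings should stay untouched; the acetate-hydrogen-bonded phenol oxygen of 10 then adds 1,4 to the enone O=C3–C2=C1 of ring D, tautomerisation re-aromatises the ring, the adduct is oxidised once more to the donor-stabilised quinone 21, and dithionite returns it to catechol 22. The closest known reaction type is the anodic (or periodate) oxidation of catechols in the presence of nucleophiles such as amines, sulfinates, enols and methanol, in which 3-substituted o-quinones are attacked at C5, the position that corresponds to C1 of ring D; what is new is a hindered phenol as the oxygen nucleophile. No ring is closed and no stereocentre is formed. Regioselectivity for C1 over C2 and C6 of ring D is needed: the C5 aryloxy group pushes electron density onto C6 and C2 and leaves C1, which has two ortho hydrogens, as the electrophilic and unhindered carbon. O- over C-attack is secured because both ortho positions and the para position of the phenol in 10 are substituted, and condensation of 20 with unoxidised 19 is held back by slow addition of 19 to an excess of 10.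

Step 13
Reactants: 22 hexadeca-O-methyl heptamer catechol
Product: 23 CNP0130704.0 (target)
Conditions: BBr3 (excess), CH2Cl2, −78 °C to rt, Ar; then MeOH/H2O, 0 °C; reverse-phase purification with acidified eluent under Ar
Reagents that add atoms: none
Why: In this Lewis-acid ether cleavage bromide attacks the methyl carbon of each boron-complexed ArO–Me unit, whereas the diaryl ether C–O bonds offer no sp3 carbon and should survive.

**Compound list**

1 | 5-bromo-1,2,3-trimethoxybenzene | COc1cc(Br)cc(OC)c1OC | starting material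
2 | 6-bromo-2,3,4-trimethoxybenzaldehyde | COc1cc(Br)c(C=O)c(OC)c1OC | intermediate
3 | 2,4,6-trimethoxyphenol | COc1cc(OC)c(O)c(OC)c1 | starting material
4 | 4-bromo-2,6-dimethoxybenzaldehyde | COc1cc(Br)cc(OC)c1C=O | starting material
5 | 2,6-dimethoxy-4-(2,4,6-trimethoxyphenoxy)benzaldehyde | COc1cc(OC)c(Oc2cc(OC)c(C=O)c(OC)c2)c(OC)c1 | intermediate
6 | 2,6-dimethoxy-4-(2,4,6-trimethoxyphenoxy)phenyl formate | COc1cc(OC)c(Oc2cc(OC)c(OC=O)c(OC)c2)c(OC)c1 | intermediate
7 | 2,6-dimethoxy-4-(2,4,6-trimethoxyphenoxy)phenol | COc1cc(OC)c(Oc2cc(OC)c(O)c(OC)c2)c(OC)c1 | intermediate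
8 | 6-[2,6-dimethoxy-4-(2,4,6-trimethoxyphenoxy)phenoxy]-2,3,4-trimethoxybenzaldehyde | COc1cc(OC)c(Oc2cc(OC)c(Oc3cc(OC)c(OC)c(OC)c3C=O)c(OC)c2)c(OC)c1 | intermediate
9 | 6-[2,6-dimethoxy-4-(2,4,6-trimethoxyphenoxy)phenoxy]-2,3,4-trimethoxyphenyl formate | COc1cc(OC)c(Oc2cc(OC)c(Oc3cc(OC)c(OC)c(OC)c3OC=O)c(OC)c2)c(OC)c1 | intermediate
10 | 6-[2,6-dimethoxy-4-(2,4,6-trimethoxyphenoxy)phenoxy]-2,3,4-trimethoxyphenol | COc1cc(OC)c(Oc2cc(OC)c(Oc3cc(OC)c(OC)c(OC)c3O)c(OC)c2)c(OC)c1 | intermediate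
11 | 2,2-dimethyl-1,3-benzodioxol-4-ol | CC1(C)Oc2cccc(O)c2O1 | starting material
12 | 6-[(2,2-dimethyl-1,3-benzodioxol-4-yl)oxy]-2,3,4-trimethoxybenzaldehyde | CC1(C)Oc2cccc(Oc3cc(OC)c(OC)c(OC)c3C=O)c2O1 | intermediate
13 | 6-[(2,2-dimethyl-1,3-benzodioxol-4-yl)oxy]-2,3,4-trimethoxyphenyl formate | CC1(C)Oc2cccc(Oc3cc(OC)c(OC)c(OC)c3OC=O)c2O1 | intermediate
14 | 6-[(2,2-dimethyl-1,3-benzodioxol-4-yl)oxy]-2,3,4-trimethoxyphenol | CC1(C)Oc2cccc(Oc3cc(OC)c(OC)c(OC)c3O)c2O1 | intermediate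
15 | 4-{6-[(2,2-dimethyl-1,3-benzodioxol-4-yl)oxy]-2,3,4-trimethoxyphenoxy}-2,6-dimethoxybenzaldehyde | CC1(C)Oc2cccc(Oc3cc(OC)c(OC)c(OC)c3Oc3cc(OC)c(C=O)c(OC)c3)c2O1 | intermediate
16 | 4-{6-[(2,2-dimethyl-1,3-benzodioxol-4-yl)oxy]-2,3,4-trimethoxyphenoxy}-2,6-dimethoxyphenyl formate | CC1(C)Oc2cccc(Oc3cc(OC)c(OC)c(OC)c3Oc3cc(OC)c(OC=O)c(OC)c3)c2O1 | intermediate
17 | 4-{6-[(2,2-dimethyl-1,3-benzodioxol-4-yl)oxy]-2,3,4-trimethoxyphenoxy}-2,6-dimethoxyphenol | CC1(C)Oc2cccc(Oc3cc(OC)c(OC)c(OC)c3Oc3cc(OC)c(O)c(OC)c3)c2O1 | intermediate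
18 | 4-{2-[3,5-dimethoxy-4-(3,4,5-trimethoxyphenoxy)phenoxy]-3,4,5-trimethoxyphenoxy}-2,2-dimethyl-1,3-benzodioxole | CC1(C)Oc2cccc(Oc3cc(OC)c(OC)c(OC)c3Oc3cc(OC)c(Oc4cc(OC)c(OC)c(OC)c4)c(OC)c3)c2O1 | intermediate
19 | 3-{2-[3,5-dimethoxy-4-(3,4,5-trimethoxyphenoxy)phenoxy]-3,4,5-trimethoxyphenoxy}benzene-1,2-diol | Oc1cccc(Oc2cc(OC)c(OC)c(OC)c2Oc2cc(OC)c(Oc3cc(OC)c(OC)c(OC)c3)c(OC)c2)c1O | intermediate
20 | 3-{2-[3,5-dimethoxy-4-(3,4,5-trimethoxyphenoxy)phenoxy]-3,4,5-trimethoxyphenoxy}cyclohexa-3,5-diene-1,2-dione (tetramer o-quinone) | O=C1C=CC=C(Oc2cc(OC)c(OC)c(OC)c2Oc2cc(OC)c(Oc3cc(OC)c(OC)c(OC)c3)c(OC)c2)C1=O | intermediate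
21 | 3-{2-[3,5-dimethoxy-4-(3,4,5-trimethoxyphenoxy)phenoxy]-3,4,5-trimethoxyphenoxy}-5-{6-[2,6-dimethoxy-4-(2,4,6-trimethoxyphenoxy)phenoxy]-2,3,4-trimethoxyphenoxy}cyclohexa-3,5-diene-1,2-dione (heptamer o-quinone) | COc1cc(OC)c(Oc2cc(OC)c(Oc3cc(OC)c(OC)c(OC)c3OC3=CC(=O)C(=O)C(Oc4cc(OC)c(OC)c(OC)c4Oc4cc(OC)c(Oc5cc(OC)c(OC)c(OC)c5)c(OC)c4)=C3)c(OC)c2)c(OC)c1 | intermediate
22 | 3-{2-[3,5-dimethoxy-4-(3,4,5-trimethoxyphenoxy)phenoxy]-3,4,5-trimethoxyphenoxy}-5-{6-[2,6-dimethoxy-4-(2,4,6-trimethoxyphenoxy)phenoxy]-2,3,4-trimethoxyphenoxy}benzene-1,2-diol (hexadeca-O-methyl heptamer catechol) | COc1cc(OC)c(Oc2cc(OC)c(Oc3cc(OC)c(OC)c(OC)c3Oc3cc(O)c(O)c(Oc4cc(OC)c(OC)c(OC)c4Oc4cc(OC)c(Oc5cc(OC)c(OC)c(OC)c5)c(OC)c4)c3)c(OC)c2)c(OC)c1 | intermediate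
23 | 3-{2-[3,5-dihydroxy-4-(3,4,5-trihydroxyphenoxy)phenoxy]-3,4,5-trihydroxyphenoxy}-5-{6-[2,6-dihydroxy-4-(2,4,6-trihydroxyphenoxy)phenoxy]-2,3,4-trihydroxyphenoxy}benzene-1,2-diol (CNP0130704.0) | Oc1cc(O)c(Oc2cc(O)c(Oc3cc(O)c(O)c(O)c3Oc3cc(O)c(O)c(Oc4cc(O)c(O)c(O)c4Oc4cc(O)c(Oc5cc(O)c(O)c(O)c5)c(O)c4)c3)c(O)c2)c(O)c1 | target

**Count and risks**

Total step count: 13. Longest linear sequence: 9 steps (steps 1, 6, 7, 8, 9, 10, 11, 12, 13, starting from 1).

Steps most likely to fail: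

Step 12 (proposed new method). The phenol 10 may be oxidised at the anode in competition with the catechol. The quinone 20 may condense with unoxidised 19. The phenol may also attack the aryloxy-bearing C5 of ring D with exchange of the ring-E ether. The fallback uses known chemistry and sets out from 19. O-Methylation (MeI, K2CO3, acetone) should give 1-{2-[3,5-dimethoxy-4-(3,4,5-trimethoxyphenoxy)phenoxy]-3,4,5-trimethoxyphenoxy}-2,3-dimethoxybenzene F1. Iridium-catalysed C–H borylation ([Ir(cod)OMe]2, dtbpy, B2pin2, THF, 80 °C) should then functionalise the only C–H of the molecule that has two ortho hydrogens, C1 of ring D, to give the ring-D pinacol boronate F2. Chan–Lam coupling of F2 with 10 (Cu(OAc)2, pyridine, B(OH)3, 4 Å sieves, MeCN, air, 60 °C) should give the octadeca-O-methyl heptamer F3. BBr3 under the conditions of step 13 converts F3 into 23, where the fallback rejoins the route.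

Step 13. Some of the sixteen methyl ethers may be cleaved incompletely, and the pyrogallol rings may be oxidised by air during aqueous work-up and chromatography. The fallback sets out from 22. The crude product of the BBr3 treatment is not isolated but acetylated in the same flask (Ac2O, pyridine, DMAP) to the octadecaacetate of the target F4, which is stable, can be purified on silica and checked for complete demethylation. Transesterification (cat. NaOMe, degassed MeOH, then acidic resin, Ar) should then release 23.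

Step 10. Copper insertion into the electron-rich, unactivated bromide 1 may be slow, and the hindered phenol 17 may decompose on prolonged heating. The fallback sets out from 17 and repeats the aldehyde relay. Coupling with the activated bromide 4 under the conditions of step 8 should give 4-{4-[6-((2,2-dimethyl-1,3-benzodioxol-4-yl)oxy)-2,3,4-trimethoxyphenoxy]-2,6-dimethoxyphenoxy}-2,6-dimethoxybenzaldehyde F5. Baeyer–Villiger oxidation and methanolysis as in step 9 should give, through the aryl formate F6, the corresponding phenol F7. O-Methylation of F7 (MeI, K2CO3, acetone) gives 18, where the fallback rejoins the route.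

**Further compounds**

F1 | step 12 | 1-{2-[3,5-dimethoxy-4-(3,4,5-trimethoxyphenoxy)phenoxy]-3,4,5-trimethoxyphenoxy}-2,3-dimethoxybenzene | COc1cccc(Oc2cc(OC)c(OC)c(OC)c2Oc2cc(OC)c(Oc3cc(OC)c(OC)c(OC)c3)c(OC)c2)c1OC
F2 | step 12 | 2-(3-{2-[3,5-dimethoxy-4-(3,4,5-trimethoxyphenoxy)phenoxy]-3,4,5-trimethoxyphenoxy}-4,5-dimethoxyphenyl)-4,4,5,5-tetramethyl-1,3,2-dioxaborolane | COc1cc(B2OC(C)(C)C(C)(C)O2)cc(Oc2cc(OC)c(OC)c(OC)c2Oc2cc(OC)c(Oc3cc(OC)c(OC)c(OC)c3)c(OC)c2)c1OC
F3 | step 12 | octadeca-O-methyl ether of the target | COc1cc(OC)c(Oc2cc(OC)c(Oc3cc(OC)c(OC)c(OC)c3Oc3cc(OC)c(OC)c(Oc4cc(OC)c(OC)c(OC)c4Oc4cc(OC)c(Oc5cc(OC)c(OC)c(OC)c5)c(OC)c4)c3)c(OC)c2)c(OC)c1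
F4 | step 13 | octadecaacetate of the target | CC(=O)Oc1cc(OC(C)=O)c(Oc2cc(OC(C)=O)c(Oc3cc(OC(C)=O)c(OC(C)=O)c(OC(C)=O)c3Oc3cc(OC(C)=O)c(OC(C)=O)c(Oc4cc(OC(C)=O)c(OC(C)=O)c(OC(C)=O)c4Oc4cc(OC(C)=O)c(Oc5cc(OC(C)=O)c(OC(C)=O)c(OC(C)=O)c5)c(OC(C)=O)c4)c3)c(OC(C)=O)c2)c(OC(C)=O)c1
F5 | step 10 | 4-{4-[6-((2,2-dimethyl-1,3-benzodioxol-4-yl)oxy)-2,3,4-trimethoxyphenoxy]-2,6-dimethoxyphenoxy}-2,6-dimethoxybenzaldehyde | CC1(C)Oc2cccc(Oc3cc(OC)c(OC)c(OC)c3Oc3cc(OC)c(Oc4cc(OC)c(C=O)c(OC)c4)c(OC)c3)c2O1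
F6 | step 10 | 4-{4-[6-((2,2-dimethyl-1,3-benzodioxol-4-yl)oxy)-2,3,4-trimethoxyphenoxy]-2,6-dimethoxyphenoxy}-2,6-dimethoxyphenyl formate | CC1(C)Oc2cccc(Oc3cc(OC)c(OC)c(OC)c3Oc3cc(OC)c(Oc4cc(OC)c(OC=O)c(OC)c4)c(OC)c3)c2O1
F7 | step 10 | 4-{4-[6-((2,2-dimethyl-1,3-benzodioxol-4-yl)oxy)-2,3,4-trimethoxyphenoxy]-2,6-dimethoxyphenoxy}-2,6-dimethoxyphenol | CC1(C)Oc2cccc(Oc3cc(OC)c(OC)c(OC)c3Oc3cc(OC)c(Oc4cc(OC)c(O)c(OC)c4)c(OC)c3)c2O1
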